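**Plan**

Numbering is that of the labdanes: C4 carries CH3 (C18) and CO2Me (C19), C10 carries CH3 (C20), C6 the acetate, C8 the methylene C17, C9 the chain C11–C16.
Retrosynthesis: the acetate is removed, then ring B is cut at C6–C7 and C9–C10 in one stroke. This splits the target into a ring A enal (C1–C6, C10, C18–C20) and (Z)-β-ocimene (C7–C9, C11–C17). The enal goes back through its enol triflate to methyl 2-oxocyclohexane-1-carboxylate.
Enabling feature: in ring B the C6 carbinol, C7H2 and the exocyclic C8=C17H2 make a 3-methylenecyclohexanol, the retron of a type 2 carbonyl-ene closure. C9 carries the chain next to C8, the retron of a conjugate ene reaction at a prenyl terminus. The ten carbons C7–C9/C11–C17 are ocimene itself, whose Z-diene is strongly disfavoured in the s-cis conformation and should stay out of the way.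
Forward: ring A is made first (C4 quaternary centre, C10 methyl, enol triflate, formyl group). Ring B is then closed and the whole dienyl chain joined in a single [3+3] double-ene annulation, and acetylation ends the route.
Stereochemistry: C4 from a valine-derived enamine auxiliary; C10 from C4 (attack anti to the pseudoaxial ester); C9 and C5 from the ene transition state (suprafacial C/H delivery gives the trans fusion); C6 from closure with the aluminium-bound oxygen equatorial; 12Z is carried in from ocimene.

Key step: step 6

Assumption: (Z)-β-ocimene is used as the commercial single geometric isomer.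
Assumption: the toluene/HMPA variant of the valine-enamine methylation is taken to give the (S) centre; were the sense opposite, L-valine tert-butyl ester would be used with no other change.

**Route**

Step 1
Reactants: 1 methyl 2-oxocyclohexane-1-carboxylate; 2 D-valine tert-butyl ester [tert-butyl (2R)-2-amino-3-methylbutanoate]
Product: 3 methyl 2-{[(2R)-1-(tert-butoxy)-3-methyl-1-oxobutan-2-yl]amino}cyclohex-1-ene-1-carboxylate
Conditions: BF3·OEt2 (cat.), benzene, reflux, Dean–Stark trap
Reagents that add atoms: none
Why: Acid-catalysed condensation (enamine formation) of the ketone carbonyl with the primary amine should give the conjugated, hydrogen-bonded enamino ester; no new stereocentre arises.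

Step 2
Reactants: 3 chiral enamino ester
Product: 6 methyl (1S)-1-methyl-2-oxocyclohexane-1-carboxylate, via lithium aza-enolate 4 (not isolated), via methylated imino ester 5 (not isolated)
Conditions: LiN(iPr)2, toluene, −78 °C; HMPA (1 equiv); MeI, −78 → −55 °C; then 1 M aq. HCl, 0 °C
Reagents that add atoms: iodomethane, CI; water, O
Why: Auxiliary-controlled alkylation of a chelated lithium aza-enolate (enamine alkylation): lithium is held by the nitrogen and the two ester carbonyls, the lithium-bound HMPA lies away from the isopropyl group and screens one face, iodomethane should enter from the other to set C4 as S, and hydrolysis of the imine returns the ketone and the auxiliary.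

Step 3
Reactants: 6 methyl (1S)-1-methyl-2-oxocyclohexane-1-carboxylate
Product: 8 methyl (1S)-1,3-dimethyl-2-oxocyclohexane-1-carboxylate (both C3 epimers), via lithium enolate 7 (not isolated)
Conditions: LiN(iPr)2, THF, −78 °C; MeI, −78 → 0 °C
Reagents that add atoms: iodomethane, CI
Why: Kinetic enolate C-alkylation at the only enolisable α-carbon (C10); the new centre forms as a mixture of epimers, which is of no consequence because it becomes sp2 in step 4.

Step 4
Reactants: 8 methyl (1S)-1,3-dimethyl-2-oxocyclohexane-1-carboxylate
Product: 10 methyl (1S)-1,3-dimethyl-2-[(trifluoromethanesulfonyl)oxy]cyclohex-2-ene-1-carboxylate, via potassium enolate 9 (not isolated)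
Conditions: KN(SiMe3)2, THF, −78 → 0 °C; PhNTf2, −78 °C → rt
Reagents that add atoms: N-phenylbis(trifluoromethanesulfonimide), O=S(=O)(N(c1ccccc1)S(=O)(=O)C(F)(F)F)C(F)(F)F
Why: Enol triflate formation: the enolate can form only toward C10 because C4 is quaternary, and O-sulfonylation should give the tetrasubstituted vinyl triflate with the C4 centre untouched.

Step 5
Reactants: 10 vinyl triflate
Product: 11 methyl (1S)-2-formyl-1,3-dimethylcyclohex-2-ene-1-carboxylate
Conditions: Pd(PPh3)4 (5 mol %), CO (3 atm), Bu3SnH (slow addition), THF, 50 °C
Reagents that add atoms: carbon monoxide, [C-]#[O+]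
Why: Reductive carbonylation (Stille-type formylation): oxidative addition of the vinyl triflate to zerovalent palladium, CO insertion and hydride transfer from tin to the acyl–palladium species should give the enal, slow addition of the stannane holding back direct reduction.

Step 6
Reactants: 11 methyl (1S)-2-formyl-1,3-dimethylcyclohex-2-ene-1-carboxylate; 12 (3Z)-3,7-dimethylocta-1,3,6-triene [(Z)-β-ocimene]
Product: 14 methyl (1S,4aR,5S,8S,8aR)-8-hydroxy-1,4a-dimethyl-6-methylidene-5-[(2Z)-3-methylpenta-2,4-dien-1-yl]decahydronaphthalene-1-carboxylate [methyl 6α-hydroxylabda-8(17),12Z,14-trien-19-oate], via ene adduct aldehyde 13 (not isolated)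
Conditions: 12 (3 equiv), MeAl(OC6H2-2,6-tBu2-4-Br)2 (2 equiv), CH2Cl2, −78 → −20 °C; aq. NaHCO3 work-up
Reagents that add atoms: none
Why: Proposed new method: the aluminium-complexed enal should be attacked at C10 by the CH terminus (C9) of the prenyl unit of 12, an allylic hydrogen of one C8 methyl passing to C5 on the same face (conjugate ene reaction, stepwise through an aluminium enolate/tertiary cation pair), and the aldehyde 13 so formed, still bound to aluminium, should at once undergo the type 2 intramolecular carbonyl-ene reaction of its 2-propenyl group, C7 bonding to C6 while the remaining methyl gives up hydrogen so that C17 becomes the exocyclic methylene. The closest known reaction type is the Lewis-acid sequential ene annulation of acrolein or methyl vinyl ketone with alkylidenecycloalkanes, together with aluminium-promoted type 2 carbonyl-ene closures to 3-methylenecyclohexanols; new here are the β,β-disubstituted enal (quaternary C10) and an acyclic trisubstituted alkene as the three-carbon partner. Ring B closes as a six-membered ring, exo with respect to the aldehyde C=O and endo with respect to the C7=C8 alkene. C10 is set by attack anti to the pseudoaxial CO2Me at C4, C9 by the ene transition state in which C8 must lie synclinal to C5 for hydrogen transfer and H9 rather than C11 sits over ring A, C5 by the suprafacial delivery of C9 and H (hence the trans fusion), and C6 by closure with the bulky aluminium-bound oxygen equatorial, a preference known for bulky methylaluminium bis(aryloxide)s and reinforced here because the axial position is syn-axial to the C20 methyl and the C19 ester. The step needs 1,4- over 1,2-attack, for which the aryloxide ligands that shield the carbonyl carbon but not the remote C10 are relied on, and reaction at the isolated trisubstituted alkene rather than at the diene, for which the Z geometry (no s-cis conformer, so no Diels–Alder path) and the six-centre hydrogen transfer open only to the prenyl unit are relied on.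

Step 7
Reactants: 14 methyl 6α-hydroxylabda-8(17),12Z,14-trien-19-oate
Product: 15 methyl (1S,4aR,5S,8S,8aR)-8-(acetyloxy)-1,4a-dimethyl-6-methylidene-5-[(2Z)-3-methylpenta-2,4-dien-1-yl]decahydronaphthalene-1-carboxylate [methyl 6α-acetoxylabda-8(17),12Z,14-trien-19-oate]
Conditions: Ac2O, DMAP, pyridine, CH2Cl2, rt
Reagents that add atoms: acetic anhydride, CC(=O)OC(C)=O
Why: DMAP-catalysed acylation of the equatorial secondary alcohol; the C6–O bond is not broken, so C6 keeps its configuration, and the ester, the exocyclic alkene and the diene are inert.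

**Compound list**

1 | methyl 2-oxocyclohexane-1-carboxylate | COC(=O)C1CCCCC1=O | starting material
2 | D-valine tert-butyl ester | CC(C)[C@@H](N)C(=O)OC(C)(C)C | starting material
3 | methyl 2-{[(2R)-1-(tert-butoxy)-3-methyl-1-oxobutan-2-yl]amino}cyclohex-1-ene-1-carboxylate | COC(=O)C1=C(N[C@H](C(C)C)C(=O)OC(C)(C)C)CCCC1 | intermediate
4 | lithium aza-enolate of 3 (N-lithiated enamino ester) | [Li+].COC(=O)C1=C([N-][C@H](C(C)C)C(=O)OC(C)(C)C)CCCC1 | intermediate
5 | methyl (1S)-2-{[(2R)-1-(tert-butoxy)-3-methyl-1-oxobutan-2-yl]imino}-1-methylcyclohexane-1-carboxylate | COC(=O)[C@@]1(C)CCCCC1=N[C@H](C(C)C)C(=O)OC(C)(C)C | intermediate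
6 | methyl (1S)-1-methyl-2-oxocyclohexane-1-carboxylate | COC(=O)[C@@]1(C)CCCCC1=O | intermediate
7 | lithium enolate of 6 | [Li+].COC(=O)[C@@]1(C)CCCC=C1[O-] | intermediate
8 | methyl (1S)-1,3-dimethyl-2-oxocyclohexane-1-carboxylate (both C3 epimers) | COC(=O)[C@@]1(C)CCCC(C)C1=O | intermediate
9 | potassium enolate of 8 | [K+].COC(=O)[C@@]1(C)CCCC(C)=C1[O-] | intermediate
10 | methyl (1S)-1,3-dimethyl-2-[(trifluoromethanesulfonyl)oxy]cyclohex-2-ene-1-carboxylate | COC(=O)[C@@]1(C)CCCC(C)=C1OS(=O)(=O)C(F)(F)F | intermediate
11 | methyl (1S)-2-formyl-1,3-dimethylcyclohex-2-ene-1-carboxylate | COC(=O)[C@@]1(C)CCCC(C)=C1C=O | intermediate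
12 | (3Z)-3,7-dimethylocta-1,3,6-triene, (Z)-β-ocimene | C=C/C(C)=C\CC=C(C)C | starting material
13 | methyl (1S,2R,3R)-3-[(3S,5Z)-2,6-dimethylocta-1,5,7-trien-3-yl]-2-formyl-1,3-dimethylcyclohexane-1-carboxylate | C=C/C(C)=C\C[C@@H](C(C)=C)[C@@]1(C)CCC[C@](C)(C(=O)OC)[C@@H]1C=O | intermediate
14 | methyl (1S,4aR,5S,8S,8aR)-8-hydroxy-1,4a-dimethyl-6-methylidene-5-[(2Z)-3-methylpenta-2,4-dien-1-yl]decahydronaphthalene-1-carboxylate | C=C/C(C)=C\C[C@H]1C(=C)C[C@H](O)[C@@H]2[C@]1(C)CCC[C@]2(C)C(=O)OC | intermediate
15 | methyl (1S,4aR,5S,8S,8aR)-8-(acetyloxy)-1,4a-dimethyl-6-methylidene-5-[(2Z)-3-methylpenta-2,4-dien-1-yl]decahydronaphthalene-1-carboxylate | C=C/C(C)=C\C[C@H]1C(=C)C[C@H](OC(C)=O)[C@@H]2[C@]1(C)CCC[C@]2(C)C(=O)OC | target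

**Step count and risks**

Total steps: 7. Longest linear sequence: 7 steps (1 → 15); 12 enters at step 6.

Steps most likely to fail:

1. Step 6 (proposed new method). Conjugate bond formation at the fully substituted C10 may be outrun by 1,2-attack on the aldehyde or by cationic consumption of the diene. Facial discrimination at C10 by the C4 centre may be weak. Closure with the oxygen axial would be followed by lactonisation onto C19. The fallback uses known chemistry, sets out from 11 and 12 and rejoins the route at 14, passing through 13, which is then isolated.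
   - 12 is oxidised at its (E)-methyl group (SeO2 cat., tBuOOH, CH2Cl2) to (2E,5Z)-2,6-dimethylocta-2,5,7-trien-1-ol F1.
   - F1 is converted with MsCl, LiCl and 2,4,6-collidine in DMF into (2E,5Z)-1-chloro-2,6-dimethylocta-2,5,7-triene F2.
   - The allylbarium reagent from F2 (Ba from BaI2 and lithium biphenylide, THF, −78 °C) adds through its CH2 terminus to the aldehyde of 11. The adduct is collected as the lactone formed when the new alkoxide attacks the neighbouring ester, (7aS)-3-[(2E,5Z)-2,6-dimethylocta-2,5,7-trien-1-yl]-4,7a-dimethyl-5,6,7,7a-tetrahydro-2-benzofuran-1(3H)-one F3.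
   - F3 is opened with KOH and 18-crown-6 in THF to potassium (1S)-2-[(3E,6Z)-1-hydroxy-3,7-dimethylnona-3,6,8-trien-1-yl]-1,3-dimethylcyclohex-2-ene-1-carboxylate F4.
   - With KH, F4 undergoes the anionic oxy-Cope rearrangement (chair transition state, E-alkene), which makes the C9–C10 bond. Quenching with aq. NH4Cl gives potassium (1S,2R,3R)-3-[(3S,5Z)-2,6-dimethylocta-1,5,7-trien-3-yl]-2-formyl-1,3-dimethylcyclohexane-1-carboxylate F5.
   - O-Methylation of F5 with MeI in DMF gives 13, and the separate, precedented type 2 carbonyl-ene closure with the same aluminium reagent gives 14.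

2. Step 5. Direct hydride reduction of the hindered vinyl–palladium intermediate may run ahead of CO insertion. The fallback sets out from 10 and returns at 11. Stille coupling of 10 with tributyl(vinyl)stannane (Pd(PPh3)4, LiCl, THF, reflux) gives methyl (1S)-2-ethenyl-1,3-dimethylcyclohex-2-ene-1-carboxylate F6. Lemieux–Johnson cleavage of its monosubstituted vinyl group (OsO4 cat., NaIO4, 2,6-lutidine, dioxane/water), which should spare the hindered tetrasubstituted ring alkene, then gives 11.

3. Step 2. Facial selectivity in the methylation of the aza-enolate may be insufficient or inverted. The fallback sets out from 1 and returns at 6. 1 is methylated without auxiliary (K2CO3, MeI, acetone) to racemic methyl 1-methyl-2-oxocyclohexane-1-carboxylate F7. The enantiomers are separated by preparative chromatography on a chiral stationary phase (supercritical CO2/MeOH), and the (S)-enantiomer 6 is carried on.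

**Further compounds**

F1 | step 6 | (2E,5Z)-2,6-dimethylocta-2,5,7-trien-1-ol | C=C/C(C)=C\C/C=C(C)/CO
F2 | step 6 | (2E,5Z)-1-chloro-2,6-dimethylocta-2,5,7-triene | C=C/C(C)=C\C/C=C(C)/CCl
F3 | step 6 | (7aS)-3-[(2E,5Z)-2,6-dimethylocta-2,5,7-trien-1-yl]-4,7a-dimethyl-5,6,7,7a-tetrahydro-2-benzofuran-1(3H)-one (C3 epimers) | C=C/C(C)=C\C/C=C(C)/CC1OC(=O)[C@@]2(C)CCCC(C)=C12
F4 | step 6 | potassium (1S)-2-[(3E,6Z)-1-hydroxy-3,7-dimethylnona-3,6,8-trien-1-yl]-1,3-dimethylcyclohex-2-ene-1-carboxylate (carbinol epimers) | C=C/C(C)=C\C/C=C(C)/CC(O)C1=C(C)CCC[C@]1(C)C(=O)[O-].[K+]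
F5 | step 6 | potassium (1S,2R,3R)-3-[(3S,5Z)-2,6-dimethylocta-1,5,7-trien-3-yl]-2-formyl-1,3-dimethylcyclohexane-1-carboxylate | C=C/C(C)=C\C[C@@H](C(C)=C)[C@@]1(C)CCC[C@](C)(C(=O)[O-])[C@@H]1C=O.[K+]
F6 | step 5 | methyl (1S)-2-ethenyl-1,3-dimethylcyclohex-2-ene-1-carboxylate | COC(=O)[C@@]1(C)CCCC(C)=C1C=C
F7 | step 2 | racemic methyl 1-methyl-2-oxocyclohexane-1-carboxylate | COC(=O)C1(C)CCCCC1=O
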